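Early on, this flask is a question of where G goes the moment it dissolves, and that is how I would answer your request for a quick number and your hunch about the gas feed.

    D.G → Z (k1 = 0.00192 /min)
    X ⇌ G, rate k2*(csat - [G]) (k2 = 0.454 /min, csat = 5.5 mM)
    D.G ⇌ Q + E (K3 = 0.107 M, k3 = 0.0366 /min)
    D + G ⇌ D.G (K4 = 130 /M, k4 = 7.13 /M/min)
    G + Q → G.Q (k5 = 0.849 /M/min)

D 0.10 M; X 5.5 mM (held); time 50 min

- at the start none of G is dissolved
- run time (flask): 50 min

- south: doubling the transfer coefficient of step 2, all else as stated
- north-east: doubling the saturation concentration of X, all else as stated

- how much Q there is at 50 min, in percent of the D charged
- concentration of G in solution at 5.0 min, in percent of saturation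
- the change that raises the amount of Q at 50 min, in percent of the D charged most ("none" if none brings more than 2 percentage points) (south / north-east / none)
- amount of Q at 50 min, in percent of the D charged, after south

Against step 4, forward rate alone and at the charged concentrations, G has a half-life of 0.97 min, far shorter than 50 min, so I treat G as a quasi-steady state, with transfer in balancing uptake by D. You then find G at 38.9 % of saturation.

That level leaves a rate, 0.0153 /min. This is the intake, the fraction of the charge bound per minute with G at its quasi-steady level.

D.G then leaves by steps 1, 3 and the back reaction of step 4. A share 39.2 % of what leaves becomes Q, and the D.G pool takes 10.7 min to fill. With D held at its charge and the return of Q and E left out, you get 23.5 % of the charge as Q.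

Doubling the saturation doubles the intake to 0.0306 /min, while doubling the transfer coefficient gives 0.0220 /min, which is less. So I choose north-east. For south I commit to a ceiling and no more: Q stays below 33.8 %.

The forecast steps the flask by hand and opens with “Take G as quasi-steady after about 1 min”. It gives a figure for yb where I gave a ceiling, and it names the same best change. The simulation stands beneath it:

| | y | sat | yb | best |
|---|---|---|---|---|
| forecast | 22.7 % | 44 % | 26.4 % | north-east |
| simulation | 22.5 % | 43.7 % | 26.1 % | north-east |

In this flask, Q rose by 0.00527 /min of the charge between 25.0 min and 50.0 min, against 0.00600 /min from share times intake. Now take the neighbour flask, charged with 0.25 M of D, the time held. Its intake falls to 0.00796 /min, which is less than in this flask, and the same share and filling time give 12.3 % of its charge as Q. The simulated neighbour flask holds 14.5 % of its charge as Q at 50.0 min.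

The numbers of this flask stand for no real mixture; no experiment stands behind them.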